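How much of each charge stands as target at the end, and how does that amount move along the row?

common to all: gas 200 mM (held)

| flask | starting material | remark | time |
|---|---|---|---|
| blue | 0.017 M | run made earlier |  |
| amber | 1.4 M | run made earlier |  |
| north | 0.012 M |  | 25 min |
| south | 0.040 M |  | 25 min |
| north-east | 0.12 M |  | 25 min |
| north-west | 0.30 M |  | 25 min |
| south-east | 1.0 M |  | 25 min |

- blue (time / min: target / %, starting material / %): 1.00: 0.6, 98.5; 1.50: 1.0, 98.2; 2.50: 4.0, 93.5; 4.00: 7.9, 88.0; 5.00: 11.8, 83.1; 8.00: 21.4, 69.6; 12.0: 29.3, 53.2
- amber (time / min: target / %, starting material / %): 0.667: 0.2, 100.2; 2.00: 1.5, 97.9; 4.00: 4.0, 94.0; 5.00: 5.1, 92.8; 8.00: 8.9, 87.7; 10.0: 8.7, 85.0; 12.0: 11.2, 82.5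

(standard deviation of a reading: 0.5 percentage points)

- at the start none of the gas is in solution
- "hardly changes" means that all values lie within two and a half points (for a concentration: within two and a half percent of the largest)
- a reading of starting material is of its free form alone

1. amount of target at the end, in percent of the starting material charged for north, south, north-east, north-west, south-east, in this order
2. how that number moves from the first to the last of them (rises, then falls / falls all the way / rises all the way / hardly changes / falls, then rises)

Target is a product of two numbers: the fraction of the charge consumed, and the target formed per starting material consumed. In the blue run at 12.0 min that second number reads 0.626, and this target share (the integral selectivity) is the figure to watch.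

Which input has to be known well? First, the charge. At 12.0 min amber has consumed 17 percentage points against blue's 47 points, yet amber's share reads 0.640. So the charge moves the fraction consumed.

Next, the lag. Blue still holds 98.2 % at 1.50 min, so we start the clock there. Blue then gives a first-order rate of 0.0601 min⁻¹, and we use it for north, whose charge is close to blue's. On that estimate north has consumed 0.756 of its charge at 25 min. Dropping the lag changes that by 0.0210.

Last, the share. It read 0.704 at 8.00 min, so it fell by 0.0779 in blue, a reading with 0.5 points of scatter in each figure behind it. Carried through north, that fall is worth 0.0589 of the charge, more than the lag's effect on target.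

So for north the share weighs more than the lag. If it stops falling, our reckoning gives north 0.474; after one more such fall, 0.415.

The forecast gives 48 %, 47 %, 45.5 %, 42 % and 29.5 %, so the row falls all the way. Its ground is that “Target per starting material consumed is about 0.65 in both runs”. Its north value lies above our range.

The flask gives 41.3 %, 40.9 %, 39.8 %, 36.9 % and 26.1 %, so the row falls all the way.

    starting material + reagent ⇌ target (K = 9.54 L mol⁻¹, k = 0.00874 L mol⁻¹ s⁻¹)
    starting material + reagent ⇌ isomer of the product (K = 13.4 L mol⁻¹, k = 0.00405 L mol⁻¹ s⁻¹)
    gas ⇌ reagent, rate k3*(csat - [reagent]) (kL = 0.00246 s⁻¹)
    reagent ⇌ dormant form (K = 1.50, k = 0.00132 s⁻¹)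

At 25.0 min north holds 30 % of its starting material and 28.8 % as isomer of the product. Its target share at that time is therefore 0.590, below the 0.626 read in blue at 12.0 min. South-east, with 57 % of its starting material left, has a target share of 0.607.

(All runs were generated by integration on assumed constants.)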